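**Retrosynthetic overview**

1. Numbering (dictyol type): ring A = cyclopentene C1–C5 (methyl C19 on C4); ring B = seven-membered ring C1, C5–C10 (C6 OH, C7 side chain C11–C17 and C20, C9 OAc, C10=C18H2). End game: C5–H and the C3=C4 olefin come from a reductive 1,3-transposition of a C3 carbinol/C4=C5 olefin; C6/C7 from a dynamic kinetic ketone hydrogenation; C9–O from allylic oxidation, then esterification with inversion.
2. Enabling feature: in ring B the C6 carbonyl lies 1,5 to the exocyclic C10=C18 olefin through C7–C8–C9 (a δ,ε-unsaturated ketone, the oxy-Cope retron). Ring B is therefore unravelled to a 1-alkenyl-3-methylenecyclopentanol (five-membered ring C1–C5–C6–C18–C10, exocyclic CH2 = future C9, alkenyl = C7=C8): C6–C18 breaks, C8–C9 forms.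
3. The carbinol comes from a bicyclic enone and a 2-lithio-1-alkene made from (S)-β-citronellene, which brings C7, C8, C11–C17, C20 and the C11 stereocentre.
4. The bicyclic enone comes from (R)-carvone: epoxide cleavage and aldol condensation contract the carvone ring to ring A + C6 (carvone C5 becomes C1; the carvone oxygen becomes a temporary C3–O relay); the isopropenyl group becomes C9, C10, C18.
5. Order of ring formation: ring A (aldol condensation), temporary five-membered carbinol ring (Barbier closure), ring B by two-atom ring expansion (anionic oxy-Cope).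

Key step: step 15

Remark: centres that are destroyed or set later (carbinol carbon of 11 and 19; C7 of 21 and 22) are carried as epimer mixtures and are left open in the SMILES.

**Route**

Step 1
Reactants: 1 (R)-carvone, (5R)-2-methyl-5-(prop-1-en-2-yl)cyclohex-2-en-1-one
Product: 2 (1R,5R)-cis-carveol
Conditions: NaBH4, CeCl3·7H2O, MeOH, 0 °C
Reagents that add atoms: none
Why: Luche 1,2-reduction of the enone; pseudo-axial hydride attack should give the 1,5-cis allylic alcohol (substrate control), which is inverted in step 2.

Step 2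
Reactants: 2 (1R,5R)-cis-carveol
Product: 3 (1S,5R)-trans-carveyl 4-nitrobenzoate
Conditions: 4-nitrobenzoic acid, PPh3, DIAD, THF, 0 → 23 °C
Reagents that add atoms: 4-nitrobenzoic acid, OC(=O)c1ccc(cc1)[N+](=O)[O-]
Why: Mitsunobu esterification with SN2 inversion gives the 1,5-trans series, which places the relay oxygen on the C1–H face of the later ring A, as step 20 requires.

Step 3
Reactants: 3 (1S,5R)-trans-carveyl 4-nitrobenzoate
Product: 4 (1S,5R)-trans-carveol
Conditions: K2CO3, MeOH, 23 °C
Reagents that add atoms: none
Why: base-catalysed transesterification frees the alcohol without touching a stereocentre.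

Step 4
Reactants: 4 (1S,5R)-trans-carveol
Product: 5 syn-epoxy alcohol (ring epoxide of 4 on the hydroxyl face)
Conditions: VO(acac)2 (cat.), t-BuOOH, CH2Cl2, 0 → 23 °C
Reagents that add atoms: tert-butyl hydroperoxide, CC(C)(C)OO
Why: hydroxyl-directed vanadium-catalysed epoxidation attacks only the allylic-alcohol olefin, syn to OH, and leaves the isopropenyl group; the oxirane centres are destroyed in step 6.

Step 5
Reactants: 5 syn-epoxy alcohol
Product: 6 tert-butyldimethylsilyl ether of 5
Conditions: TBSCl, imidazole, DMF, 23 °C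
Reagents that add atoms: tert-butyldimethylsilyl chloride, C[Si](C)(Cl)C(C)(C)C
Why: standard silylation protects the relay oxygen for the organometallic, base and hydride steps that follow.

Step 6
Reactants: 6 silyl ether of the epoxy alcohol
Product: 8 keto aldehyde (3S,5S)-5-(TBS-oxy)-6-oxo-3-(prop-1-en-2-yl)heptanal, via diol 7 (not isolated)
Conditions: H5IO6, THF/H2O, 0 → 23 °C
Reagents that add atoms: water, O
Why: periodic acid opens the epoxide to the vicinal diol and cleaves it (Malaprade glycol cleavage), which unzips the carvone ring between its former olefinic carbons and leaves both stereocentres untouched.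

Step 7
Reactants: 8 keto aldehyde
Product: 9 (3S,5R)-3-(TBS-oxy)-2-methyl-5-(prop-1-en-2-yl)cyclopent-1-ene-1-carbaldehyde
Conditions: Bn2NH·CF3CO2H (cat.), toluene, 50 °C
Reagents that add atoms: none
Why: intramolecular aldol condensation through the aldehyde enamine (aldehyde α-carbon onto the methyl ketone, then dehydration) forms ring A as the tetrasubstituted enal; the mild ammonium salt is chosen so that the α-silyloxy ketone centre is not epimerised before ring closure.

Step 8
Reactants: 9 cyclopentene carbaldehyde
Product: 10 allylic chloride, the 5-(3-chloroprop-1-en-2-yl) analogue of 9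
Conditions: Ca(OCl)2, solid CO2, CH2Cl2/H2O, 0 °C
Reagents that add atoms: calcium hypochlorite, [Ca+2].[O-]Cl.[O-]Cl
Why: ene-type chlorination by HOCl made in the flask should convert the electron-rich 1,1-disubstituted isopropenyl olefin into the 2-substituted allyl chloride, while the enal olefin is deactivated.

Step 9
Reactants: 10 allylic chloride
Product: 11 bicyclic dienol 5-(TBS-oxy)-4-methyl-1-methylidene-1,2,3,5,6,6a-hexahydropentalen-3-ol (carbinol epimers)
Conditions: zinc dust, NaI (cat.), sat. aq NH4Cl/THF, 23 °C
Reagents that add atoms: none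
Why: intramolecular Barbier allylation of the aldehyde closes the five-membered carbinol ring; either allyl terminus gives the same 3-methylenecyclopentanol, and the new carbinol centre is removed in step 10.

Step 10
Reactants: 11 bicyclic dienol
Product: 12 bicyclic enone 5-(TBS-oxy)-4-methyl-1-methylidene-2,5,6,6a-tetrahydropentalen-3(1H)-one
Conditions: MnO2, CH2Cl2, 23 °C
Reagents that add atoms: none
Why: neutral MnO2 oxidation of the allylic alcohol gives the ketone without base, so the skipped exocyclic olefin should not migrate.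

Step 11
Reactants: 13 (S)-β-citronellene, (3S)-3,7-dimethylocta-1,6-diene
Product: 15 (3E,6S)-2,6-dimethylocta-3,7-dien-2-ol, via hydroxy selenide 14 (not isolated)
Conditions: N-(phenylseleno)phthalimide, H2O, CSA (cat.), CH2Cl2, 23 °C; then 30% H2O2, pyridine, 0 → 23 °C
Reagents that add atoms: water, O
Why: Markovnikov hydroxyselenation of the trisubstituted olefin (much faster than the vinyl group), then selenoxide syn-elimination, which can only run away from the fully substituted carbinol carbon, should give the E-allylic tertiary alcohol of the side chain.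

Step 12
Reactants: 15 dienol
Product: 16 (3S,5E)-7-hydroxy-3,7-dimethyloct-5-en-2-one
Conditions: PdCl2 (cat.), CuCl, O2 (1 atm), DMF/H2O, 23 °C
Reagents that add atoms: water, O
Why: Wacker oxidation converts only the terminal vinyl group into the methyl ketone; the hindered internal E-olefin is inert and the α-stereocentre should not enolise under these conditions.

Step 13
Reactants: 16 methyl ketone
Product: 17 2,4,6-triisopropylbenzenesulfonylhydrazone of 16 (E at C=N)
Conditions: 2,4,6-triisopropylbenzenesulfonyl hydrazide, THF, 23 °C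
Reagents that add atoms: 2,4,6-triisopropylbenzenesulfonyl hydrazide, NNS(=O)(=O)c1c(C(C)C)cc(C(C)C)cc1C(C)C
Why: acid-free hydrazone formation gives the Shapiro precursor with the sulfonamide nitrogen syn to the methyl group.

Step 14
Reactants: 17 sulfonylhydrazone; 12 bicyclic enone
Product: 19 tertiary bis-allylic carbinol (carbinol epimers), via vinyllithium 18 (not isolated)
Conditions: 17, n-BuLi (3.1 equiv), THF, −78 → 0 °C; CeCl3, −78 °C; then 12; AcOH quench
Reagents that add atoms: none
Why: Shapiro reaction: the hydrazone dianion forms at the methyl group and loses sulfinate and N2 to give the 2-lithio-1-alkene with the neighbouring stereocentre untouched; its organocerium derivative adds 1,2 to the enolisable enone, and the new carbinol configuration is irrelevant because that carbon becomes the carbonyl in step 15.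

Step 15
Reactants: 19 tertiary bis-allylic carbinol
Product: 21 ring-expanded hydroazulenone (C7 epimers), via dipotassium enolate 20 (not isolated)
Conditions: KH, 18-crown-6, THF, 0 → 23 °C; AcOH, −78 °C
Reagents that add atoms: none
Why: Deprotonation gives the potassium alkoxide of a 1,5-dien-3-ol (C8=C7–C6–C18–C10=C9) whose central C6–C18 bond belongs to the five-membered ring; the charge-accelerated [3,3] shift (anionic oxy-Cope rearrangement, closest known type: alkoxide-accelerated ring expansions of alkenyl cycloalkanols) breaks C6–C18 and forms C8–C9, so the ring C1–C5–C6–C18–C10 becomes the seven-membered ring C1–C10–C9–C8–C7–C6–C5 and C18 is left as the exocyclic methylene on C10. Ring B is thus closed by suprafacial sigmatropic C8–C9 bond formation in a chair-like six-centre array bridged by C5–C1 (a bicyclo[3.2.1]octane-shaped transition state), not by an end-to-end cyclisation. The enolate C6(OK)=C7 forms regiospecifically; C1, C3 and C11 are not involved and keep their configuration, while the only new stereocentre, C7, arises unselectively on protonation and is set in step 17. The selectivity needed is rearrangement through the side-chain alkenyl group, not through the ring A olefin and not by simple retro-allyl fragmentation: the ring A olefin could react only through a strained norbornane-like transition state, and because both termini of the allyl unit are CH2 groups even a dissociative [1,3] recombination gives the same constitution. Both carbinol epimers of 19 should converge on 21.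

Step 16
Reactants: 21 hydroazulenone
Product: 22 (9S)-9-hydroxy ketone (C7 epimers)
Conditions: SeO2 (0.5 equiv), t-BuOOH, CH2Cl2, 23 °C
Reagents that add atoms: tert-butyl hydroperoxide, CC(C)(C)OO
Why: Riley-type SeO2 allylic hydroxylation (ene reaction, then [2,3]-shift) of the 1,1-disubstituted olefin should attack the allylic CH2 (C9), not the allylic methine C1, and return the exocyclic olefin; oxygen is expected on the C1–H face, anti to the ring A carbon C2 that flanks C10, and this centre is inverted in step 18.

Step 17
Reactants: 22 (9S)-9-hydroxy ketone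
Product: 23 (6S,7R,9S)-6,9-diol
Conditions: RuCl2[(R)-xylbinap][(R)-daipen] (cat.), t-BuOK (cat.), H2 (8 atm), i-PrOH, 25 °C
Reagents that add atoms: none
Why: dynamic kinetic asymmetric hydrogenation of an α-substituted ketone: base equilibrates C7 through the enolate while the chiral ruthenium hydride reduces one C7 epimer faster, delivering hydride anti to the branched side chain (OH cis to the side chain) on the C6 face selected by the catalyst; C=C bonds are not reduced.

Step 18
Reactants: 23 6,9-diol
Product: 24 (9R)-9-acetate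
Conditions: AcOH, PPh3, DIAD, toluene, 0 → 23 °C
Reagents that add atoms: acetic acid, CC(O)=O
Why: Mitsunobu esterification inverts C9 and installs the acetate in one operation; the C6 carbinol (flanked by the ring-fusion sp2 carbon and the branched C7) is too hindered and the tertiary C15 carbinol cannot react.

Step 19
Reactants: 24 9-acetate
Product: 25 C3,C6,C15-triol 9-acetate
Conditions: HF·pyridine, pyridine/THF, 0 → 23 °C
Reagents that add atoms: none
Why: buffered fluoride desilylation frees the C3 relay carbinol and leaves the allylic acetate and the tertiary allylic alcohol intact.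

Step 20
Reactants: 25 triol acetate
Product: 28 target, (1S,5R,6S,7R,9R,11S)-configured 9-acetoxy-6,15-diol, via sulfonylhydrazine 26 (not isolated), via allylic diazene 27 (not isolated)
Conditions: 2-nitrobenzenesulfonyl hydrazide, PPh3, DEAD, N-methylmorpholine, −30 → 23 °C
Reagents that add atoms: none
Why: reductive 1,3-transposition of an allylic alcohol: Mitsunobu displacement at the least hindered secondary carbinol C3 (inversion), loss of sulfinic acid, then retro-ene loss of N2 from the allylic diazene, which delivers hydrogen to C5 on the face of the C–N bond (opposite the original C3–O, hence trans to C1–H) and moves the olefin to C3=C4.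

**Compound list**

1 | (R)-carvone | CC1=CC[C@H](CC1=O)C(C)=C | starting material
2 | (1R,5R)-cis-carveol | CC1=CC[C@H](C[C@H]1O)C(C)=C | intermediate
3 | (1S,5R)-trans-carveyl 4-nitrobenzoate | CC1=CC[C@H](C[C@@H]1OC(=O)c2ccc(cc2)[N+](=O)[O-])C(C)=C | intermediate
4 | (1S,5R)-trans-carveol | CC1=CC[C@H](C[C@@H]1O)C(C)=C | intermediate
5 | syn-epoxy alcohol of 4 | C[C@@]12O[C@@H]1C[C@H](C[C@@H]2O)C(C)=C | intermediate
6 | TBS ether of 5 | C[C@@]12O[C@@H]1C[C@H](C[C@@H]2O[Si](C)(C)C(C)(C)C)C(C)=C | intermediate
7 | vicinal diol from epoxide opening (not isolated) | C[C@]1(O)[C@H](O)C[C@H](C[C@@H]1O[Si](C)(C)C(C)(C)C)C(C)=C | intermediate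
8 | (3S,5S)-5-(TBS-oxy)-6-oxo-3-(prop-1-en-2-yl)heptanal | CC(=O)[C@@H](O[Si](C)(C)C(C)(C)C)C[C@@H](CC=O)C(C)=C | intermediate
9 | (3S,5R)-3-(TBS-oxy)-2-methyl-5-(prop-1-en-2-yl)cyclopent-1-ene-1-carbaldehyde | O=CC1=C(C)[C@@H](O[Si](C)(C)C(C)(C)C)C[C@@H]1C(C)=C | intermediate
10 | 5-(3-chloroprop-1-en-2-yl) analogue of 9 | O=CC1=C(C)[C@@H](O[Si](C)(C)C(C)(C)C)C[C@@H]1C(=C)CCl | intermediate
11 | 5-(TBS-oxy)-4-methyl-1-methylidene-1,2,3,5,6,6a-hexahydropentalen-3-ol (carbinol epimers) | C=C1CC(O)C2=C(C)[C@@H](O[Si](C)(C)C(C)(C)C)C[C@H]12 | intermediate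
12 | 5-(TBS-oxy)-4-methyl-1-methylidene-2,5,6,6a-tetrahydropentalen-3(1H)-one | C=C1CC(=O)C2=C(C)[C@@H](O[Si](C)(C)C(C)(C)C)C[C@H]12 | intermediate
13 | (S)-β-citronellene | C=C[C@@H](C)CCC=C(C)C | starting material
14 | β-hydroxy phenylselenide (not isolated) | C=C[C@@H](C)CCC([Se]c1ccccc1)C(C)(C)O | intermediate
15 | (3E,6S)-2,6-dimethylocta-3,7-dien-2-ol | C=C[C@@H](C)C/C=C/C(C)(C)O | intermediate
16 | (3S,5E)-7-hydroxy-3,7-dimethyloct-5-en-2-one | CC(=O)[C@@H](C)C/C=C/C(C)(C)O | intermediate
17 | 2,4,6-triisopropylbenzenesulfonylhydrazone of 16 | C/C(=N\NS(=O)(=O)c1c(C(C)C)cc(C(C)C)cc1C(C)C)[C@@H](C)C/C=C/C(C)(C)O | intermediate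
18 | 2-lithio-1-alkene, lithium alkoxide (not isolated) | [Li]C(=C)[C@@H](C)C/C=C/C(C)(C)O[Li] | intermediate
19 | 3-[(3S,5E)-7-hydroxy-3,7-dimethylocta-1,5-dien-2-yl] carbinol of the bicyclic diene (carbinol epimers) | C=C1CC(O)(C(=C)[C@@H](C)C/C=C/C(C)(C)O)C2=C(C)[C@@H](O[Si](C)(C)C(C)(C)C)C[C@H]12 | intermediate
20 | dipotassium C6 enolate / C15 alkoxide (not isolated) | C=C1[C@H]2C[C@H](O[Si](C)(C)C(C)(C)C)C(C)=C2C(O[K])=C([C@@H](C)C/C=C/C(C)(C)O[K])CC1 | intermediate
21 | 3-(TBS-oxy)-6-oxo hydroazulene with C4=C5 and C10=C18 olefins and full side chain (C7 epimers) | C=C1[C@H]2C[C@H](O[Si](C)(C)C(C)(C)C)C(C)=C2C(=O)C([C@@H](C)C/C=C/C(C)(C)O)CC1 | intermediate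
22 | (9S)-9-hydroxy derivative of 21 (C7 epimers) | C=C1[C@H]2C[C@H](O[Si](C)(C)C(C)(C)C)C(C)=C2C(=O)C([C@@H](C)C/C=C/C(C)(C)O)C[C@@H]1O | intermediate
23 | (6S,7R,9S)-6,9-diol | C=C1[C@H]2C[C@H](O[Si](C)(C)C(C)(C)C)C(C)=C2[C@@H](O)[C@@H]([C@@H](C)C/C=C/C(C)(C)O)C[C@@H]1O | intermediate
24 | (9R)-9-acetate of the 6-ol | C=C1[C@H]2C[C@H](O[Si](C)(C)C(C)(C)C)C(C)=C2[C@@H](O)[C@@H]([C@@H](C)C/C=C/C(C)(C)O)C[C@H]1OC(C)=O | intermediate
25 | desilylated C3,C6,C15-triol 9-acetate | C=C1[C@H]2C[C@H](O)C(C)=C2[C@@H](O)[C@@H]([C@@H](C)C/C=C/C(C)(C)O)C[C@H]1OC(C)=O | intermediate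
26 | C3 N-(2-nitrobenzenesulfonyl)hydrazine, inverted at C3 (not isolated) | C=C1[C@H]2C[C@@H](N(N)S(=O)(=O)c3ccccc3[N+](=O)[O-])C(C)=C2[C@@H](O)[C@@H]([C@@H](C)C/C=C/C(C)(C)O)C[C@H]1OC(C)=O | intermediate
27 | C3 allylic diazene (not isolated) | C=C1[C@H]2C[C@@H](N=N)C(C)=C2[C@@H](O)[C@@H]([C@@H](C)C/C=C/C(C)(C)O)C[C@H]1OC(C)=O | intermediate
28 | target (CNP0312076.1) | C=C1[C@H]2CC=C(C)[C@@H]2[C@@H](O)[C@@H]([C@@H](C)C/C=C/C(C)(C)O)C[C@H]1OC(C)=O | target

**Step count and risks**

Total steps: 20. Longest linear sequence: 17 (steps 1–10 and 14–20); the side-chain branch is steps 11–13.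

Steps most likely to fail:

1. Step 15 (ring expansion). The tertiary homoallylic alkoxide may fragment by retro-allylation faster than it rearranges, or the base may move the skipped exocyclic olefin into conjugation. The fallback sets out from 19 and comes back at 21 and keeps the same bond reorganisation in a neutral manifold: both hydroxyls of 19 are silylated (TMSOTf, Et3N, CH2Cl2, −78 °C) to the bis-trimethylsilyl ether F1; F1 is heated in degassed toluene (sealed, base-washed tube, 190 °C) for the thermal siloxy-Cope rearrangement to the silyl enol ether F2; K2CO3 in MeOH then releases the ketone and the tertiary alcohol to give 21.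

2. Step 17 (dynamic kinetic hydrogenation). Epimerisation at C7 may be slower than hydride transfer, the catalyst may be mismatched with the existing stereocentres, or the base may erode the C3 centre through the extended enolate. The fallback sets out from 22 and comes back at 23 and uses substrate-controlled reduction with recycling: 22 is silylated (TESCl, imidazole) to the 9-O-triethylsilyl ketone F5; L-Selectride at −78 °C adds hydride anti to the side chain in each C7 epimer and should give the cis-alcohol F6 and its 6,7-bis-epimer F7, which are separated; F7 is returned to F5 by Dess–Martin oxidation and brief Et3N equilibration of C7; F6 is desilylated at C9 only (PPTS, MeOH, 0 °C) to give 23.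

3. Step 16 (allylic hydroxylation). The [2,3]-shift may deliver oxygen to the other face of C9, or to both faces. The fallback sets out from 21 and comes back at 24 and makes the sequence stereoconvergent: the (9R)-9-hydroxy ketone F3 is separated and hydrogenated as in step 17 to the (6S,7R,9R)-diol F4, which is then acetylated with retention at the unhindered C9 carbinol (Ac2O, pyridine, DMAP, −20 °C) in place of the Mitsunobu inversion, giving 24.

Further compounds
F1 | step 15 | bis-trimethylsilyl ether of 19 | C=C1CC(O[Si](C)(C)C)(C(=C)[C@@H](C)C/C=C/C(C)(C)O[Si](C)(C)C)C2=C(C)[C@@H](O[Si](C)(C)C(C)(C)C)C[C@H]12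
F2 | step 15 | C6 trimethylsilyl enol ether, C15 trimethylsilyl ether of ring-expanded ketone | C=C1[C@H]2C[C@H](O[Si](C)(C)C(C)(C)C)C(C)=C2C(O[Si](C)(C)C)=C([C@@H](C)C/C=C/C(C)(C)O[Si](C)(C)C)CC1
F3 | step 16 | (9R)-9-hydroxy ketone, C9 epimer of 22 | C=C1[C@H]2C[C@H](O[Si](C)(C)C(C)(C)C)C(C)=C2C(=O)C([C@@H](C)C/C=C/C(C)(C)O)C[C@H]1O
F4 | step 16 | (6S,7R,9R)-6,9-diol | C=C1[C@H]2C[C@H](O[Si](C)(C)C(C)(C)C)C(C)=C2[C@@H](O)[C@@H]([C@@H](C)C/C=C/C(C)(C)O)C[C@H]1O
F5 | step 17 | 9-O-triethylsilyl ether of 22 | C=C1[C@H]2C[C@H](O[Si](C)(C)C(C)(C)C)C(C)=C2C(=O)C([C@@H](C)C/C=C/C(C)(C)O)C[C@@H]1O[Si](CC)(CC)CC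
F6 | step 17 | (6S,7R)-cis-alcohol, 9-O-triethylsilyl ether | C=C1[C@H]2C[C@H](O[Si](C)(C)C(C)(C)C)C(C)=C2[C@@H](O)[C@@H]([C@@H](C)C/C=C/C(C)(C)O)C[C@@H]1O[Si](CC)(CC)CC
F7 | step 17 | 6,7-bis-epimer of F6 | C=C1[C@H]2C[C@H](O[Si](C)(C)C(C)(C)C)C(C)=C2[C@H](O)[C@H]([C@@H](C)C/C=C/C(C)(C)O)C[C@@H]1O[Si](CC)(CC)CC
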